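After 2.50 d the maple run has made 30.4 % left-handed product, the cedar run 29.7 % and the alder run 30.9 %, and two chemists read these numbers in opposite ways.

| setting | maple | cedar | alder | flask |
|---|---|---|---|---|
| left-handed substrate | 35 mM | 55 mM | 25 mM | 25 mM |
| right-handed substrate | 35 mM | 55 mM | 25 mM | 25 mM |
| gas | 4.2 mM (held) | 4.2 mM (held) | 4.2 mM (held) | 4.2 mM (held) |
| catalyst | 2 mol% | 2 mol% | 2 mol% | 2 mol% |
| added ligand | 0.26 mM | 0.26 mM | 0.13 mM | 0.26 mM |
| remark | run made earlier | run made earlier | run made earlier |  |

- maple (time / d: left-handed product / %): 0.833: 11.4; 1.67: 21.9; 2.50: 30.4; 3.00: 34.6; 4.00: 40.9; 5.00: 44.7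
- cedar (time / d: left-handed product / %): 0.833: 10.6; 1.67: 20.6; 2.50: 29.7; 3.00: 33.8; 4.00: 40.8; 5.00: 45.8
- alder (time / d: left-handed product / %): 0.417: 5.7; 0.833: 10.8; 1.25: 17.4; 2.50: 30.9; 5.00: 44.6

(standard deviation of a reading: 0.5 percentage points)

- catalyst is single-handed; left-handed substrate and right-handed substrate are mirror images of each other, charged as a racemate, each of them at the stated concentration
- the numbers in the tables scatter with a standard deviation of 0.5 percentage points
- at the start none of the gas is in solution

* apparent order in catalyst when 20 % of the left-handed substrate and right-handed substrate together are converted (percent change of the rate of making left-handed product for one percent more catalyst charged)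

The first chemist holds that the added ligand counts catalyst out. The flask has 0.500 mM of catalyst against 0.26 mM of added ligand. If each ligand ties up one catalyst for good, the working part is one minus ligand over catalyst, the spare share: 48.0 %. The rate then follows charged catalyst minus ligand, so with the reagent held steady, the order is one over the spare share, 2.08.

The second chemist answers that at 2.50 d the runs lie within 1.2 percentage points of each other, at a scatter of 0.5 points, although the spare shares differ: maple 62.9 %, cedar 76.4 %, alder 74.0 %. This is the forecast, 1, on the ground that “Such a rate depends only on concentration ratios, multiplied by catalyst”. Catalyst stood at 2 mol% of the left-handed substrate in maple, cedar and alder alike, so both positions are inference. With the reagent held steady, my own reckoning gives two ends, 1 for a ligand that binds loosely and 2.08 for one that binds for good, and I read the runs as leaning to the lower.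

    reagent + catalyst + right-handed substrate → catalyst + right-handed product (k = 1.80 M⁻² s⁻¹)
    gas ⇌ reagent, rate k2*(csat - [reagent]) (kL = 7.50 × 10⁻⁵ s⁻¹)
    reagent + catalyst + left-handed substrate → catalyst + left-handed product (k = 4.40 M⁻² s⁻¹)
    catalyst + added ligand ⇌ idle complex, settled at all times (K = 8800 M⁻¹)

The flask gives 0.92, beside the forecast's 1 and under 2.08: at 20 % conversion, one percent more catalyst brings 0.92 percent more rate of making left-handed product. At 3.00 d free catalyst in the flask stands at 62.0 % of the charged catalyst, above the spare share of 48.0 %, and the idle complex, the off-cycle form, holds 38.0 % of it, with 26.8 % of the added ligand still free. The spare share is a count for added ligand wholly bound, and that is the region of the first chemist's order. For alder against maple, at equal reagent, the count asks 0.841 of maple's pace in percent per day, yet at 2.50 d alder read 30.9 % against maple's 30.4 %.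

The numbers in the tables were generated by integration from invented constants; scatter was added.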